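All carbon labels (C1–C15) use guaiane numbering: ring A is C1–C5 (C3 carbonyl, C4 bearing C15), ring B is C1, C5–C10, C11 is the carbinol carbon on C7, C14 the methyl on C10.

## Analysis of the target

Torilin (28) is a hydroazulene: a cyclopentenone (ring A, C3 ketone, C4=C5, methyl C15 on C4) fused through the C1–C5 bond to a cycloheptane (ring B). Because C5 is sp2, the ring fusion has only one stereocentre, C1. All four stereocentres sit on ring B: C1 (R), C7 (S), C8 (R) and C10 (S). The C1 hydrogen, the C10 methyl, the C8 oxygen and the C7 side chain lie on the same face, so C7/C8 are cis and C8/C10 are cis-1,3. C7 carries a tertiary acetate, C11(CH3)2OAc, and C8 carries the (Z)-2-methylbut-2-enoate (angelate). The angelate isomerises to its E isomer with acid, base, nucleophiles or heat. The tertiary acetate can eliminate or migrate to a free C8 hydroxyl. C1 is γ to the enone carbonyl and can epimerise through the dienol. The hard part is the seven-membered ring with a bulky C11 group cis to the acylated C8: with the C8 oxygen and C10 methyl both pseudoequatorial, the cis C7 substituent is pseudoaxial, so equilibration cannot be relied on to place it. The strategy rests on the sp2 carbon C5 lying between C4 of ring A and C6 of ring B. A conjugated diene C4=C5–C6=C7 is the metathesis image of an alkyne C5≡C6 flanked by two terminal alkenes on a chain branched at the propargylic carbon C1.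

## Retrosynthetic reasoning

**C8 ester.** Torilin 28 is cut at the C8 O–acyl bond into alcohol 25 and angelic acid 26. The Z-enoate is the most fragile group, so it is put on last, through the mixed anhydride 27, and never meets fluoride, palladium or strong base.

**C8 silyl ether.** Alcohol 25 comes from silyl ether 24. The silyl group has to survive from the Morita–Baylis–Hillman stage onwards, and its removal must not set off acetate migration from O11 to O8.

**C4–C15.** Methyl enone 24 is cut at C4–C15 to iodoenone 23 and then to enone 22. Leaving C4 as CH keeps the alkene that starts the metathesis monosubstituted. The price is two steps: α-iodination of the enone and a methyl cross-coupling.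

**C3 ketal and C11.** Enone 22 comes from ketal 21, acetate 21 from carbinol 20, and 20 from ester 19 by cutting C11–C12 and C11–C13. The ketal keeps C4=C5 an isolated alkene while two methyl groups are added to the ester. The acetate is installed before the ketal is opened, because the tertiary acetate tolerates the mild acid needed.

**C7–H.** Ester 19 comes from dienoate 18 by conjugate reduction of the C6=C7 bond. C7 is created when the ester enolate is protonated, and this must happen under kinetic control, anti to the C8 silyloxy group. It is not left to equilibration, which would favour the trans ester.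

**Key disconnection.** Dienoate 18 is cut at C4=C5 and C6=C7 to the open-chain dienyne 17. This is the only place where one sp2 carbon (C5) is shared by both rings, so one alkyne can serve both ring closures. What is gained is an acyclic precursor whose three stereocentres (C1, C8, C10) can be set without any ring constraint. The forward cascade must start at the vinyl group so that ring A closes first.

**C7–C8.** Dienyne 17 comes from allylic alcohol 16, and 16 from aldehyde 13 and acrylate 14 by a Morita–Baylis–Hillman reaction, with 15 as the unisolated first adduct. C8 is 1,3 to C10 in an open chain, so the substrate cannot relay its configuration; the new centre is set by the catalyst.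

**C2–C3–C4 arm.** Aldehyde 13 comes from alcohol 12, 12 from vinyl ketone 10 (through 11), 10 from diol 9, and 9 from aldehyde 8 by cutting C3–C4 (vinyl addition). Aldehyde carbon C3 is traced to the terminal alkene of the allyl group in 6 (through ozonide 7). The vinyl dioxolane cannot be brought in as an electrophile, because a carbon next to a ketal is neopentyl-like and inert to enolates. It is therefore grown from an allyl group.

**C5≡C6 and C8–OH.** Alkynol 6 comes from lactol 5 and lactone 4. One lactone carbonyl gives the alkyne by one-carbon homologation, and the ring oxygen gives the C8 hydroxyl.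

**C1–C2.** Allyl lactone 4 is cut at C1–C2 to lactone 3. Alkylating the six-membered enolate trans to the C10 methyl sets C1 from C10 by 1,2-induction in a ring.

**C10.** Lactone 3 comes from half-ester 1 through hydroxy acid 2. The C10 stereocentre is bought, and the choice of which arm is reduced decides which lactone enantiomer forms.

## Alternatives that were turned down

**Alternative 1:** Ring B is cut at C6–C7 and C9–C10, a formal [4+3] between the exocyclic diene of triene A2 (C6=C5–C1=C10, with the C3 enol ether and C4 methyl already in ring A) and the vinylcarbenoid from diazo ester A3. In the forward step Rh2(PTAD)4 (the enantiomer that gives S at C10) decomposes A3, the carbenoid cyclopropanates the C5=C6 methylene, and the cis-divinylcyclopropane undergoes Cope rearrangement to cycloheptadiene A1.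
- In its favour: it is convergent, makes two C–C bonds and ring B in one step, sets C10 by the catalyst, and arrives with C15, the C3 oxygen, the C8 oxygen and the C11 carbon in place. On convergence, and on having C15 from the start, it is stronger than the chosen route.
- Against it: A1 has only C10 as a stereocentre. C1 would be set by protonation when the methoxydiene is hydrolysed, with only the C10 methyl to steer it. C7 and C8 would come from a β-keto ester whose C7 epimerises freely and settles trans to the C8 oxygen, the opposite of 28.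
- Also against it: A2 is a cross-conjugated triene prone to double-bond shift and dimerisation, the carbenoid must choose the methylene over the enol ether and the ethylidene, and the ethylidene geometry must be pure to fix C10.
- In comparison, the chosen route fixes C1, C8 and C10 before any ring is made and creates no stereocentre in the ring-forming step, so only C7 remains to be set on the bicycle.

**Alternative 2:** Ring A is cut at C1–C2 and annulated onto a finished cycloheptene. In the forward step Ph3PAuSbF6 activates the terminal alkyne of the tertiary propargylic pivalate A5, the pivalate shifts from C4 to C3, and the resulting gold carbenoid carbon C2 closes onto ring carbon C1. Hydrolysis of the dienyl pivalate gives cyclopentenone A4, which is the same compound as 24.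
- In its favour: it ends two steps from 28 with the enone and C15 already present and needs no iodination or cross-coupling. On the endgame it is clearly stronger.
- Against it: A5, a cycloheptene that already carries C7, C8, C10 and the tertiary acetate, must be made first, so the key step does nothing for the medium ring. C1 is created only in the gold step, its configuration depends on the C4 propargylic centre and the neighbouring C10 methyl, and C4 would have to be made as one epimer. A cationic gold catalyst next to a tertiary acetate and a tertiary propargylic ester invites ionisation and 1,3-shift to an allenyl ester.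
- In comparison, the chosen route builds both rings from a chain in one operation and sets C1 early in a six-membered lactone.

**Alternative 3:** The bicycle is cut at C1–C5 and C8–C9, an intramolecular (4+3) between a furan (C5–C8, ester on C7) and an oxyallyl cation, both contained in chloromethyl ketone A7. In the forward step Et3N and LiClO4 ionise the chloroketone to the C1–C10(O)–C9 oxyallyl cation, which adds across furan carbons C5 and C8 to give the oxygen-bridged tricycle A6. Later β-elimination of the bridge oxygen from C5 would release the C4=C5 enone and the C8 hydroxyl.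
- In its favour: both rings, the C8 oxygen and, after bridge opening, the enone come from an achiral furan, C15 is present from the start, and the rigid bridged scaffold offers a convex face for later additions. On getting the C8 oxygen and the enone without separate steps it is stronger.
- Against it: the furan is deactivated by its ester towards an electrophilic oxyallyl cation. Absolute configuration can come only from the C4 centre of the tether, which is destroyed later. C10 emerges as a ketone and must be converted to the methyl-bearing stereocentre by olefination and face-selective reduction. C1 sits α to that ketone and can epimerise, and C7 still has to be set.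
- In comparison, the chosen route needs fewer redox corrections after ring formation and carries C10 from a chiral starting material.

Key step: step 12

## Route

Assumption: methyl hydrogen (R)-3-methylglutarate (1) is taken as a commercial half-ester of high enantiomeric purity.

Step 1
Reactants: 1 methyl hydrogen (R)-3-methylglutarate
Product: 3 (S)-4-methyltetrahydro-2H-pyran-2-one, via (S)-5-hydroxy-3-methylpentanoic acid 2 (not isolated)
Conditions: NaH, THF, 0 °C; LiBH4, 0 °C → reflux; then 3 M HCl, rt
Reagents that add atoms: none
Why: As its sodium carboxylate the acid arm is inert to LiBH4, so only the ester arm is reduced (chemoselective ester reduction), and acidification closes the δ-lactone. Because the ester arm becomes the CH2O end, the (R)-half-ester gives the (S)-lactone; the stereocentre (later C10) is not touched.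

Step 2
Reactants: 3 (S)-4-methyltetrahydro-2H-pyran-2-one
Product: 4 (3R,4S)-3-allyl-4-methyltetrahydro-2H-pyran-2-one
Conditions: LiN(iPr)2, THF, −78 °C; allyl bromide, −78 → −40 °C
Reagents that add atoms: allyl bromide C=CCBr
Why: Alkylation of a lactone lithium enolate with a reactive allylic halide. The electrophile enters anti to the neighbouring C10 methyl of the half-chair enolate, giving the trans lactone and so C1 (R).

Step 3
Reactants: 4 (3R,4S)-3-allyl-4-methyltetrahydro-2H-pyran-2-one
Product: 5 (3R,4S)-3-allyl-4-methyltetrahydro-2H-pyran-2-ol (anomeric mixture)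
Conditions: iBu2AlH (1.1 equiv), CH2Cl2, −78 °C; aq. Rochelle salt
Reagents that add atoms: none
Why: Partial reduction of a lactone to the lactol; the tetrahedral aluminate is stable at −78 °C, so over-reduction to the diol is avoided.

Step 4
Reactants: 5 (3R,4S)-3-allyl-4-methyltetrahydro-2H-pyran-2-ol
Product: 6 (3S,4R)-4-ethynyl-3-methylhept-6-en-1-ol
Conditions: dimethyl (1-diazo-2-oxopropyl)phosphonate, K2CO3, MeOH, 0 °C → rt
Reagents that add atoms: dimethyl (1-diazo-2-oxopropyl)phosphonate CC(=O)C(=[N+]=[N-])P(=O)(OC)OC
Why: Ohira–Bestmann homologation of the open hydroxy-aldehyde form of the lactol gives the terminal alkyne (C5≡C6) and frees the C8 hydroxyl in one operation. Most of the material rests as the closed lactol, which limits enolisation at C1.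

Step 5
Reactants: 6 (3S,4R)-4-ethynyl-3-methylhept-6-en-1-ol
Product: 8 (3R,4S)-3-ethynyl-6-hydroxy-4-methylhexanal, via secondary ozonide 7 (not isolated)
Conditions: O3, CH2Cl2, −78 °C, stopped at the first blue tinge; PPh3, −78 °C → rt
Reagents that add atoms: ozone [O-][O+]=O
Why: Ozonolysis with reductive work-up; the monosubstituted alkene reacts far faster with ozone than the terminal alkyne, so the allyl group alone is cut to the C3 aldehyde.

Step 6
Reactants: 8 (3R,4S)-3-ethynyl-6-hydroxy-4-methylhexanal
Product: 9 (3RS,5R,6S)-5-ethynyl-6-methyloct-1-ene-3,8-diol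
Conditions: CH2=CHMgBr (3.5 equiv), THF, −78 → 0 °C; aq. NH4Cl
Reagents that add atoms: vinylmagnesium bromide C=C[Mg]Br
Why: Grignard 1,2-addition to the aldehyde, with two further equivalents consumed by the O–H and C≡C–H protons. The C3 carbinol forms as both epimers, which does not matter because it is oxidised in the next step.

Step 7
Reactants: 9 (3RS,5R,6S)-5-ethynyl-6-methyloct-1-ene-3,8-diol
Product: 10 (5R,6S)-5-ethynyl-8-hydroxy-6-methyloct-1-en-3-one
Conditions: activated MnO2 (excess), CH2Cl2, rt
Reagents that add atoms: none
Why: MnO2 oxidises the allylic alcohol and leaves the saturated primary alcohol alone (chemoselective allylic oxidation). The vinyl ketone is used at once to avoid oligomerisation.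

Step 8
Reactants: 10 (5R,6S)-5-ethynyl-8-hydroxy-6-methyloct-1-en-3-one
Product: 12 (3S,4R)-4-ethynyl-3-methyl-5-(2-vinyl-1,3-dioxolan-2-yl)pentan-1-ol, via trimethylsilyl ether 11 (not isolated)
Conditions: Me3SiOCH2CH2OSiMe3, Me3SiOTf (cat.), CH2Cl2, −78 → −30 °C; pyridine; then K2CO3 (cat.), MeOH, 0 °C
Reagents that add atoms: 1,2-bis(trimethylsilyloxy)ethane C[Si](C)(C)OCCO[Si](C)(C)C
Why: Aprotic ketalisation with the bis-silyl ether of ethylene glycol under silyl triflate catalysis. At low temperature the silylated diol attacks the activated carbonyl carbon and not the β-carbon, so the vinyl group survives; the primary hydroxyl is silylated in passing and released by basic methanolysis.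

Step 9
Reactants: 12 (3S,4R)-4-ethynyl-3-methyl-5-(2-vinyl-1,3-dioxolan-2-yl)pentan-1-ol
Product: 13 (3S,4R)-4-ethynyl-3-methyl-5-(2-vinyl-1,3-dioxolan-2-yl)pentanal
Conditions: Dess–Martin periodinane, NaHCO3, CH2Cl2, 0 °C → rt
Reagents that add atoms: none
Why: Buffered Dess–Martin oxidation of a primary alcohol to the aldehyde; the ketal and alkyne are inert, and the stereocentres are β and γ to the new carbonyl and cannot epimerise.

Step 10
Reactants: 13 (3S,4R)-4-ethynyl-3-methyl-5-(2-vinyl-1,3-dioxolan-2-yl)pentanal; 14 1,1,1,3,3,3-hexafluoropropan-2-yl acrylate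
Product: 16 methyl (3R,5S,6R)-6-ethynyl-3-hydroxy-5-methyl-2-methylidene-7-(2-vinyl-1,3-dioxolan-2-yl)heptanoate, via hexafluoroisopropyl ester 15 (not isolated)
Conditions: β-isocupreidine (10 mol%), DMF, −55 °C; then MeOH, Et3N, −55 °C → rt
Reagents that add atoms: methanol CO
Why: Enantioselective Morita–Baylis–Hillman reaction of an activated acrylate under a cinchona-derived amino-phenol catalyst. The quinuclidine nitrogen adds to the acrylate and the phenolic OH organises the aldol step, so the catalyst and not the remote C10 centre sets C8 (R). The activated ester is then exchanged for the methyl ester by mild methanolysis.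

Step 11
Reactants: 16 methyl (3R,5S,6R)-6-ethynyl-3-hydroxy-5-methyl-2-methylidene-7-(2-vinyl-1,3-dioxolan-2-yl)heptanoate
Product: 17 methyl (3R,5S,6R)-3-[(tert-butyldimethylsilyl)oxy]-6-ethynyl-5-methyl-2-methylidene-7-(2-vinyl-1,3-dioxolan-2-yl)heptanoate
Conditions: tBuMe2SiCl, imidazole, DMF, rt
Reagents that add atoms: tert-butyldimethylsilyl chloride CC(C)(C)[Si](C)(C)Cl
Why: Standard silylation of a secondary allylic alcohol under non-acidic conditions that leave the ketal intact. The bulky silyl ether later shields one face of C7.

Step 12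
Reactants: 17 methyl (3R,5S,6R)-3-[(tert-butyldimethylsilyl)oxy]-6-ethynyl-5-methyl-2-methylidene-7-(2-vinyl-1,3-dioxolan-2-yl)heptanoate
Product: 18 methyl (6R,8S,8aR)-6-[(tert-butyldimethylsilyl)oxy]-8-methyl-6,7,8,8a-tetrahydro-1H-spiro[azulene-2,2'-[1,3]dioxolane]-5-carboxylate
Conditions: second-generation Grubbs catalyst (H2IMes)(PCy3)Cl2Ru=CHPh (10 mol%), toluene (0.005 M), 80 °C, argon sparge
Reagents that add atoms: none
Why: The benzylidene exchanges onto the vinyl group (C4), the only monosubstituted alkene, to give Ru=C4H–C3. This carbene adds across the tethered alkyne in the exo sense (C4 bonds to C5), and opening of the ruthenacyclobutene closes the five-membered ring A with the C4=C5 bond and moves the carbene to C6. The conjugated C6 carbene then undergoes ring-closing alkene metathesis onto C7 of the acrylate, closing the seven-membered ring B with the C6=C7 bond and releasing Ru=CH2 as chain carrier. One molecule of ethene, not two, is lost per turnover. The closest known reaction type is the tandem dienyne ring-closing metathesis to fused bicyclic 1,3-dienes with ruthenium carbenes. No stereocentre is created; C1, C8 and C10 are spectators, and because C1 carries both tethers the rings must fuse at C1–C5. The step needs initiation at the vinyl end, since a start at the acrylate end would close two six-membered rings. This is secured because the acrylate is 1,1-disubstituted, electron-poor and flanked by the silyl ether, and so cannot load the catalyst. Exo closure is secured by the preference for a five- over a six-membered ring, and high dilution suppresses intermolecular metathesis.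

Step 13
Reactants: 18 methyl (6R,8S,8aR)-6-[(tert-butyldimethylsilyl)oxy]-8-methyl-6,7,8,8a-tetrahydro-1H-spiro[azulene-2,2'-[1,3]dioxolane]-5-carboxylate
Product: 19 methyl (5S,6R,8S,8aR)-6-[(tert-butyldimethylsilyl)oxy]-8-methyl-4,5,6,7,8,8a-hexahydro-1H-spiro[azulene-2,2'-[1,3]dioxolane]-5-carboxylate
Conditions: Cu(OAc)2 (5 mol%), 1,2-bis(diphenylphosphino)benzene, (EtO)2MeSiH, t-BuOH, toluene, 0 °C → rt
Reagents that add atoms: none
Why: Copper hydride conjugate reduction: hydrocupration of the α,β-bond puts hydride on C6, while C4=C5 is shielded by the spiro-ketal and becomes an isolated alkene. The copper enolate is protonated by tert-butanol on the face anti to the C8 silyloxy group, which allylic strain with the enolate turns pseudoaxial, so C7 (S) forms with the ester cis to the C8 oxygen under kinetic control.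

Step 14
Reactants: 19 methyl (5S,6R,8S,8aR)-6-[(tert-butyldimethylsilyl)oxy]-8-methyl-4,5,6,7,8,8a-hexahydro-1H-spiro[azulene-2,2'-[1,3]dioxolane]-5-carboxylate
Product: 20 2-[(5S,6R,8S,8aR)-6-[(tert-butyldimethylsilyl)oxy]-8-methyl-4,5,6,7,8,8a-hexahydro-1H-spiro[azulene-2,2'-[1,3]dioxolan]-5-yl]propan-2-ol
Conditions: MeLi, CeCl3, THF, −78 → 0 °C
Reagents that add atoms: methyllithium [Li]C
Why: Double addition of a methylcerium reagent to the ester gives the C11 tertiary carbinol. The organocerium is nucleophilic but weakly basic, so neither the ester nor the intermediate methyl ketone is enolised and the kinetically set C7 is kept.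

Step 15
Reactants: 20 2-[(5S,6R,8S,8aR)-6-[(tert-butyldimethylsilyl)oxy]-8-methyl-4,5,6,7,8,8a-hexahydro-1H-spiro[azulene-2,2'-[1,3]dioxolan]-5-yl]propan-2-ol
Product: 21 2-[(5S,6R,8S,8aR)-6-[(tert-butyldimethylsilyl)oxy]-8-methyl-4,5,6,7,8,8a-hexahydro-1H-spiro[azulene-2,2'-[1,3]dioxolan]-5-yl]propan-2-yl acetate
Conditions: Ac2O, DMAP, Et3N, CH2Cl2, 40 °C
Reagents that add atoms: acetic anhydride CC(=O)OC(C)=O
Why: DMAP-catalysed acetylation through the N-acetylpyridinium ion is strong enough for a tertiary alcohol, and the basic medium leaves the ketal and silyl ether intact.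

Step 16
Reactants: 21 2-[(5S,6R,8S,8aR)-6-[(tert-butyldimethylsilyl)oxy]-8-methyl-4,5,6,7,8,8a-hexahydro-1H-spiro[azulene-2,2'-[1,3]dioxolan]-5-yl]propan-2-yl acetate
Product: 22 2-[(5S,6R,8S,8aR)-6-[(tert-butyldimethylsilyl)oxy]-8-methyl-2-oxo-1,2,4,5,6,7,8,8a-octahydroazulen-5-yl]propan-2-yl acetate
Conditions: PPTS, acetone/H2O, 40 °C
Reagents that add atoms: water O
Why: The allylic ketal hydrolyses easily through a stabilised oxocarbenium ion and gives the C3 enone with C4=C5 already in place. The acid is too weak to cleave the secondary silyl ether, ionise the tertiary acetate or enolise towards C1.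

Step 17
Reactants: 22 2-[(5S,6R,8S,8aR)-6-[(tert-butyldimethylsilyl)oxy]-8-methyl-2-oxo-1,2,4,5,6,7,8,8a-octahydroazulen-5-yl]propan-2-yl acetate
Product: 23 2-[(5S,6R,8S,8aR)-6-[(tert-butyldimethylsilyl)oxy]-3-iodo-8-methyl-2-oxo-1,2,4,5,6,7,8,8a-octahydroazulen-5-yl]propan-2-yl acetate
Conditions: I2, pyridine, CH2Cl2, rt
Reagents that add atoms: iodine II
Why: Pyridine-mediated α-iodination of a cyclic enone: reversible conjugate addition of pyridine, iodination of the enolate at C4 and elimination (addition–elimination of the Baylis–Hillman type). No other position of the molecule is nucleophilic.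

Step 18
Reactants: 23 2-[(5S,6R,8S,8aR)-6-[(tert-butyldimethylsilyl)oxy]-3-iodo-8-methyl-2-oxo-1,2,4,5,6,7,8,8a-octahydroazulen-5-yl]propan-2-yl acetate
Product: 24 2-[(5S,6R,8S,8aR)-6-[(tert-butyldimethylsilyl)oxy]-3,8-dimethyl-2-oxo-1,2,4,5,6,7,8,8a-octahydroazulen-5-yl]propan-2-yl acetate
Conditions: Me4Sn, Pd2(dba)3 (5 mol%), AsPh3, CuI, NMP, 80 °C
Reagents that add atoms: tetramethylstannane C[Sn](C)(C)C
Why: Stille coupling of an α-iodoenone with a methyl stannane; the neutral conditions spare the acetate, the silyl ether and the C1 centre, and install C15.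

Step 19
Reactants: 24 2-[(5S,6R,8S,8aR)-6-[(tert-butyldimethylsilyl)oxy]-3,8-dimethyl-2-oxo-1,2,4,5,6,7,8,8a-octahydroazulen-5-yl]propan-2-yl acetate
Product: 25 2-[(5S,6R,8S,8aR)-6-hydroxy-3,8-dimethyl-2-oxo-1,2,4,5,6,7,8,8a-octahydroazulen-5-yl]propan-2-yl acetate
Conditions: HF·pyridine, pyridine, THF, 0 °C → rt
Reagents that add atoms: none
Why: Buffered fluoride desilylation; the weakly acidic, non-basic medium does not generate a free alkoxide, which is what would carry the acetyl group from O11 to O8.

Step 20
Reactants: 25 2-[(5S,6R,8S,8aR)-6-hydroxy-3,8-dimethyl-2-oxo-1,2,4,5,6,7,8,8a-octahydroazulen-5-yl]propan-2-yl acetate; 26 angelic acid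
Product: 28 torilin, via angelic 2,4,6-trichlorobenzoic anhydride 27 (not isolated)
Conditions: 26, 2,4,6-Cl3C6H2COCl, Et3N, toluene, rt; then 25, 80 °C
Reagents that add atoms: none
Why: Yamaguchi esterification: the alcohol attacks the unhindered angeloyl carbonyl of the mixed anhydride. Without a nucleophilic amine catalyst the Z double bond does not isomerise, and the configuration at C8 is retained because only the O–H bond reacts.

## Compound list

1 | methyl hydrogen (R)-3-methylglutarate | COC(=O)C[C@H](C)CC(=O)O | starting material
2 | (S)-5-hydroxy-3-methylpentanoic acid | OCC[C@H](C)CC(=O)O | intermediate (not isolated)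
3 | (S)-4-methyltetrahydro-2H-pyran-2-one | O=C1C[C@@H](C)CCO1 | intermediate
4 | (3R,4S)-3-allyl-4-methyltetrahydro-2H-pyran-2-one | O=C1[C@H](CC=C)[C@@H](C)CCO1 | intermediate
5 | (3R,4S)-3-allyl-4-methyltetrahydro-2H-pyran-2-ol, anomeric mixture | OC1[C@H](CC=C)[C@@H](C)CCO1 | intermediate
6 | (3S,4R)-4-ethynyl-3-methylhept-6-en-1-ol | C#C[C@H](CC=C)[C@@H](C)CCO | intermediate
7 | (3S,4R)-4-ethynyl-3-methyl-5-(1,2,4-trioxolan-3-yl)pentan-1-ol | C#C[C@H](CC1OCOO1)[C@@H](C)CCO | intermediate (not isolated)
8 | (3R,4S)-3-ethynyl-6-hydroxy-4-methylhexanal | C#C[C@H](CC=O)[C@@H](C)CCO | intermediate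
9 | (3RS,5R,6S)-5-ethynyl-6-methyloct-1-ene-3,8-diol | C#C[C@H](CC(O)C=C)[C@@H](C)CCO | intermediate
10 | (5R,6S)-5-ethynyl-8-hydroxy-6-methyloct-1-en-3-one | C#C[C@H](CC(=O)C=C)[C@@H](C)CCO | intermediate
11 | {[(3S,4R)-4-ethynyl-3-methyl-5-(2-vinyl-1,3-dioxolan-2-yl)pentyl]oxy}trimethylsilane | C#C[C@H](CC1(C=C)OCCO1)[C@@H](C)CCO[Si](C)(C)C | intermediate (not isolated)
12 | (3S,4R)-4-ethynyl-3-methyl-5-(2-vinyl-1,3-dioxolan-2-yl)pentan-1-ol | C#C[C@H](CC1(C=C)OCCO1)[C@@H](C)CCO | intermediate
13 | (3S,4R)-4-ethynyl-3-methyl-5-(2-vinyl-1,3-dioxolan-2-yl)pentanal | C#C[C@H](CC1(C=C)OCCO1)[C@@H](C)CC=O | intermediate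
14 | 1,1,1,3,3,3-hexafluoropropan-2-yl acrylate | C=CC(=O)OC(C(F)(F)F)C(F)(F)F | starting material
15 | 1,1,1,3,3,3-hexafluoropropan-2-yl (3R,5S,6R)-6-ethynyl-3-hydroxy-5-methyl-2-methylidene-7-(2-vinyl-1,3-dioxolan-2-yl)heptanoate | C#C[C@H](CC1(C=C)OCCO1)[C@@H](C)C[C@@H](O)C(=C)C(=O)OC(C(F)(F)F)C(F)(F)F | intermediate (not isolated)
16 | methyl (3R,5S,6R)-6-ethynyl-3-hydroxy-5-methyl-2-methylidene-7-(2-vinyl-1,3-dioxolan-2-yl)heptanoate | C#C[C@H](CC1(C=C)OCCO1)[C@@H](C)C[C@@H](O)C(=C)C(=O)OC | intermediate
17 | methyl (3R,5S,6R)-3-[(tert-butyldimethylsilyl)oxy]-6-ethynyl-5-methyl-2-methylidene-7-(2-vinyl-1,3-dioxolan-2-yl)heptanoate | C#C[C@H](CC1(C=C)OCCO1)[C@@H](C)C[C@@H](O[Si](C)(C)C(C)(C)C)C(=C)C(=O)OC | intermediate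
18 | methyl (6R,8S,8aR)-6-[(tert-butyldimethylsilyl)oxy]-8-methyl-6,7,8,8a-tetrahydro-1H-spiro[azulene-2,2'-[1,3]dioxolane]-5-carboxylate | CC(C)(C)[Si](C)(C)O[C@@H]1C[C@H](C)[C@H]2CC3(OCCO3)C=C2C=C1C(=O)OC | intermediate
19 | methyl (5S,6R,8S,8aR)-6-[(tert-butyldimethylsilyl)oxy]-8-methyl-4,5,6,7,8,8a-hexahydro-1H-spiro[azulene-2,2'-[1,3]dioxolane]-5-carboxylate | CC(C)(C)[Si](C)(C)O[C@@H]1C[C@H](C)[C@H]2CC3(OCCO3)C=C2C[C@@H]1C(=O)OC | intermediate
20 | 2-[(5S,6R,8S,8aR)-6-[(tert-butyldimethylsilyl)oxy]-8-methyl-4,5,6,7,8,8a-hexahydro-1H-spiro[azulene-2,2'-[1,3]dioxolan]-5-yl]propan-2-ol | CC(C)(C)[Si](C)(C)O[C@@H]1C[C@H](C)[C@H]2CC3(OCCO3)C=C2C[C@@H]1C(C)(C)O | intermediate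
21 | 2-[(5S,6R,8S,8aR)-6-[(tert-butyldimethylsilyl)oxy]-8-methyl-4,5,6,7,8,8a-hexahydro-1H-spiro[azulene-2,2'-[1,3]dioxolan]-5-yl]propan-2-yl acetate | CC(C)(C)[Si](C)(C)O[C@@H]1C[C@H](C)[C@H]2CC3(OCCO3)C=C2C[C@@H]1C(C)(C)OC(C)=O | intermediate
22 | 2-[(5S,6R,8S,8aR)-6-[(tert-butyldimethylsilyl)oxy]-8-methyl-2-oxo-1,2,4,5,6,7,8,8a-octahydroazulen-5-yl]propan-2-yl acetate | CC(C)(C)[Si](C)(C)O[C@@H]1C[C@H](C)[C@H]2CC(=O)C=C2C[C@@H]1C(C)(C)OC(C)=O | intermediate
23 | 2-[(5S,6R,8S,8aR)-6-[(tert-butyldimethylsilyl)oxy]-3-iodo-8-methyl-2-oxo-1,2,4,5,6,7,8,8a-octahydroazulen-5-yl]propan-2-yl acetate | CC(C)(C)[Si](C)(C)O[C@@H]1C[C@H](C)[C@H]2CC(=O)C(I)=C2C[C@@H]1C(C)(C)OC(C)=O | intermediate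
24 | 2-[(5S,6R,8S,8aR)-6-[(tert-butyldimethylsilyl)oxy]-3,8-dimethyl-2-oxo-1,2,4,5,6,7,8,8a-octahydroazulen-5-yl]propan-2-yl acetate | CC(C)(C)[Si](C)(C)O[C@@H]1C[C@H](C)[C@H]2CC(=O)C(C)=C2C[C@@H]1C(C)(C)OC(C)=O | intermediate
25 | 2-[(5S,6R,8S,8aR)-6-hydroxy-3,8-dimethyl-2-oxo-1,2,4,5,6,7,8,8a-octahydroazulen-5-yl]propan-2-yl acetate | O[C@@H]1C[C@H](C)[C@H]2CC(=O)C(C)=C2C[C@@H]1C(C)(C)OC(C)=O | intermediate
26 | angelic acid, (Z)-2-methylbut-2-enoic acid | C/C=C(/C)C(=O)O | starting material
27 | (Z)-2-methylbut-2-enoic 2,4,6-trichlorobenzoic anhydride | C/C=C(/C)C(=O)OC(=O)c1c(Cl)cc(Cl)cc1Cl | intermediate (not isolated)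
28 | torilin, (5S,6R,8S,8aR)-5-(2-acetoxypropan-2-yl)-3,8-dimethyl-2-oxo-1,2,4,5,6,7,8,8a-octahydroazulen-6-yl (Z)-2-methylbut-2-enoate | C/C=C(/C)C(=O)O[C@@H]1C[C@H](C)[C@H]2CC(=O)C(C)=C2C[C@@H]1C(C)(C)OC(C)=O | target

## Step count and least certain steps

Total: 20 steps. Longest linear sequence: 20 steps from 1 (the route is linear; 14 and 26 are purchased).

**Step 12 (key step).** Loading of the catalyst onto the vinyl group may be slow, because the neighbouring ketal carbon is fully substituted. The carbene can then start at the terminal alkyne, and endo-type closure or alkyne oligomerisation competes. The final closure onto the hindered, electron-poor acrylate may also lag, so the monocyclic carbene is lost to intermolecular metathesis. Fallback, from 17 back to 18: the two ring closures are separated. Heating 17 with PtCl2 in toluene brings about the skeletal cycloisomerisation of the 1,6-enyne, which needs no metathesis carbene and, for lack of allylic hydrogens on the alkene side, cannot divert to an ene product. It gives the 1-vinylcyclopentene methyl (3R,5S)-3-[(tert-butyldimethylsilyl)oxy]-5-[(8R)-7-ethenyl-1,4-dioxaspiro[4.4]non-6-en-8-yl]-2-methylidenehexanoate F1. The diene and acrylate ends of F1 are then joined by ring-closing metathesis with the second-generation Hoveyda–Grubbs catalyst (H2IMes)Cl2Ru=CH(C6H4-2-OiPr), which returns to 18.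

**Step 13.** Three processes can spoil it: delivery of hydride to C4 (1,6-reduction), loss of the silyloxy group from the C7 enolate by β-elimination, and protonation of the enolate on the face syn to the silyl ether, which gives the C7 epimer. The last is the most likely, because the required cis ester is the less stable one. Fallback, from 18 back to 20: the order of events is changed so that no enolate is formed. Addition of MeLi/CeCl3 to the dienoate 18 gives the dienyl carbinol 2-[(6R,8S,8aR)-6-[(tert-butyldimethylsilyl)oxy]-8-methyl-6,7,8,8a-tetrahydro-1H-spiro[azulene-2,2'-[1,3]dioxolan]-5-yl]propan-2-ol F2. Hydroxyl-directed hydrogenation of F2 with [Ir(cod)(PCy3)(py)]PF6 and H2 in CH2Cl2 saturates only the C6=C7 bond next to the carbinol, from the face away from the C8 silyl ether, and returns to 20.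

**Step 10.** The chiral amine catalyst has to override a substrate with its own stereocentres, and conversion of aliphatic aldehydes is slow, so poor facial selectivity at C8 or stalling with consumption of the aldehyde in side condensations is possible. Fallback, from 13 back to 16: catalyst control is given up in favour of separation. The reaction of 13 with methyl acrylate and DABCO in methanol gives 16 together with its C8 epimer, methyl (3S,5S,6R)-6-ethynyl-3-hydroxy-5-methyl-2-methylidene-7-(2-vinyl-1,3-dioxolan-2-yl)heptanoate F3. The two are diastereomers and are separated by chromatography, and 16 continues at step 11.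

**Step 8.** The diol reagent may add to the β-carbon of the vinyl ketone instead of the carbonyl, or the enone may polymerise under the silyl triflate, so the vinyl group is lost. Fallback, from 10 back to 12: the alkene is masked while the ketal is made. Me3SiBr and ethylene glycol in CH2Cl2 add HBr to the enone and ketalise the resulting β-bromo ketone to (3S,4R)-5-[2-(2-bromoethyl)-1,3-dioxolan-2-yl]-4-ethynyl-3-methylpentan-1-ol F4. KOtBu in THF then eliminates HBr and returns to 12.

**Step 17.** The β-carbon of the enone (C5) is fully substituted, so the conjugate addition of pyridine that starts the iodination may be too slow, leaving the enone unchanged or inviting enolisation towards C1 on forcing. Fallback, from 22 back to 24 without passing 23: C15 is brought in as formaldehyde. Heating 22 with PhSH, aqueous CH2O and Et3N in ethanol gives the thiomethylated enone 2-[(5S,6R,8S,8aR)-6-[(tert-butyldimethylsilyl)oxy]-8-methyl-2-oxo-3-[(phenylsulfanyl)methyl]-1,2,4,5,6,7,8,8a-octahydroazulen-5-yl]propan-2-yl acetate F5. Desulfurisation of F5 with deactivated Raney Ni in acetone gives 24.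

## Further compounds

F1 | step 12 | methyl (3R,5S)-3-[(tert-butyldimethylsilyl)oxy]-5-[(8R)-7-ethenyl-1,4-dioxaspiro[4.4]non-6-en-8-yl]-2-methylidenehexanoate | C=CC1=CC2(OCCO2)C[C@@H]1[C@@H](C)C[C@@H](O[Si](C)(C)C(C)(C)C)C(=C)C(=O)OC
F2 | step 13 | 2-[(6R,8S,8aR)-6-[(tert-butyldimethylsilyl)oxy]-8-methyl-6,7,8,8a-tetrahydro-1H-spiro[azulene-2,2'-[1,3]dioxolan]-5-yl]propan-2-ol | CC(C)(C)[Si](C)(C)O[C@@H]1C[C@H](C)[C@H]2CC3(OCCO3)C=C2C=C1C(C)(C)O
F3 | step 10 | methyl (3S,5S,6R)-6-ethynyl-3-hydroxy-5-methyl-2-methylidene-7-(2-vinyl-1,3-dioxolan-2-yl)heptanoate | C#C[C@H](CC1(C=C)OCCO1)[C@@H](C)C[C@H](O)C(=C)C(=O)OC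
F4 | step 8 | (3S,4R)-5-[2-(2-bromoethyl)-1,3-dioxolan-2-yl]-4-ethynyl-3-methylpentan-1-ol | C#C[C@H](CC1(CCBr)OCCO1)[C@@H](C)CCO
F5 | step 17 | 2-[(5S,6R,8S,8aR)-6-[(tert-butyldimethylsilyl)oxy]-8-methyl-2-oxo-3-[(phenylsulfanyl)methyl]-1,2,4,5,6,7,8,8a-octahydroazulen-5-yl]propan-2-yl acetate | CC(C)(C)[Si](C)(C)O[C@@H]1C[C@H](C)[C@H]2CC(=O)C(CSc3ccccc3)=C2C[C@@H]1C(C)(C)OC(C)=O
A1 | alternative 1 | methyl (8S)-6-[(tert-butyldimethylsilyl)oxy]-2-methoxy-3,8-dimethyl-1,4,7,8-tetrahydroazulene-5-carboxylate | CC(C)(C)[Si](C)(C)OC1=C(C(=O)OC)CC2=C(CC(OC)=C2C)[C@@H](C)C1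
A2 | alternative 1 | 4-ethylidene-1-methoxy-2-methyl-3-methylidenecyclopent-1-ene | CC=C1CC(OC)=C(C)C1=C
A3 | alternative 1 | methyl 3-[(tert-butyldimethylsilyl)oxy]-2-diazobut-3-enoate | C=C(O[Si](C)(C)C(C)(C)C)C(=[N+]=[N-])C(=O)OC
A4 | alternative 2 | 2-[(5S,6R,8S,8aR)-6-[(tert-butyldimethylsilyl)oxy]-3,8-dimethyl-2-oxo-1,2,4,5,6,7,8,8a-octahydroazulen-5-yl]propan-2-yl acetate (identical with 24) | CC(C)(C)[Si](C)(C)O[C@@H]1C[C@H](C)[C@H]2CC(=O)C(C)=C2C[C@@H]1C(C)(C)OC(C)=O
A5 | alternative 2 | 2-{2-[(tert-butyldimethylsilyl)oxy]-4-methyl-6-[2-(pivaloyloxy)but-3-yn-2-yl]cyclohept-5-en-1-yl}propan-2-yl acetate, ring centres as in 28, either C4 epimer | C#CC(C)(OC(=O)C(C)(C)C)C1=C[C@@H](C)C[C@@H](O[Si](C)(C)C(C)(C)C)[C@@H](C(C)(C)OC(C)=O)C1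
A6 | alternative 3 | oxygen-bridged (C5–O–C8) tricyclic keto ester with C10 ketone, C3 dioxolane, C4 methyl and C6=C7 methyl enoate (guaiane numbering) | O1[C@@H]2CC(=O)[C@H]3CC4(OCCO4)[C@@H](C)[C@]13C=C2C(=O)OC
A7 | alternative 3 | methyl 5-{1-[2-(4-chloro-3-oxobutyl)-1,3-dioxolan-2-yl]ethyl}furan-3-carboxylate | COC(=O)c1coc(c1)C(C)C1(OCCO1)CCC(=O)CCl
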